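**Strategy.** Ring B (the dihydropyranone O1–C2–C3–C4–C4a–C8a) is disconnected at the acyl–ring bond C4–C4a. The key step is an intramolecular Friedel–Crafts acylation of (S)-3-(3,5-dihydroxy-2-methylphenoxy)butanoic acid. In one operation it closes ring B and delivers the complete 2,8-dimethylchromanone core, with the C2 stereocentre (set earlier by Mitsunobu inversion) untouched. It exploits the phloroglucinol-type ring A: C4a is ortho/para to all three oxygens (O1, C5–OH, C7–OH) and is the only open ortho position of O1, because C8 carries the methyl group. C6 prenylation and a palladium-catalysed asymmetric dearomative geranylation at C8 then complete the target.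

Key step: step 4

Numbering: chromane numbering throughout (O1, C2, C3, C4, C4a, C5–C8, C8a); ring A is the carbocycle, ring B the oxygen heterocycle. The target is (2S,8R).
Remark: benzyl (R)-3-hydroxybutanoate 3 is taken as a purchasable ester of the chiral-pool acid.
Remark: the sense of induction of the ligand in step 6 cannot be predicted with certainty; the enantiomer that proves to give 8R is the one used.

**Step 1**
Reactants: 1 2,4,6-trihydroxybenzaldehyde
Product: 2 2,4-bis(benzyloxy)-6-hydroxybenzaldehyde
Conditions: BnBr (2.1 equiv), K2CO3, DMF, 0 °C to rt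
Reagents that add atoms: benzyl bromide, BrCc1ccccc1
Why: Williamson etherification takes the para hydroxyl and one ortho hydroxyl, while the last ortho hydroxyl is held in a strong hydrogen bond to the formyl group and stays free, which fixes the later regiochemistry.

**Step 2**
Reactants: 2 2,4-bis(benzyloxy)-6-hydroxybenzaldehyde; 3 benzyl (R)-3-hydroxybutanoate
Product: 4 benzyl (S)-3-[3,5-bis(benzyloxy)-2-formylphenoxy]butanoate
Conditions: PPh3, DIAD, THF, 0 °C to rt
Reagents that add atoms: none
Why: Mitsunobu etherification of the acidic salicylaldehyde-type phenol with the secondary alcohol proceeds by SN2 displacement of the oxyphosphonium group, so the R carbinol centre is inverted to the S ether centre that becomes C2.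

**Step 3**
Reactants: 4 benzyl (S)-3-[3,5-bis(benzyloxy)-2-formylphenoxy]butanoate
Product: 5 (S)-3-(3,5-dihydroxy-2-methylphenoxy)butanoic acid
Conditions: H2 (3 bar), 10% Pd/C, EtOAc/AcOH, rt
Reagents that add atoms: none
Why: Catalytic hydrogenolysis should remove both benzyl ethers and the benzyl ester and reduce the electron-rich formyl group through its benzylic alcohol to the methyl group (the future C8 methyl), while the non-benzylic C2–O bond is not touched.

**Step 4**
Reactants: 5 (S)-3-(3,5-dihydroxy-2-methylphenoxy)butanoic acid
Product: 6 (S)-5,7-dihydroxy-2,8-dimethylchroman-4-one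
Conditions: P2O5/MeSO3H (1:10 w/w, Eaton's reagent), moderate dilution, rt; ice-water quench
Reagents that add atoms: none
Why: The acid is converted in the P2O5/MeSO3H medium into a mixed anhydride or acylium ion, which is attacked by the ring carbon that becomes C4a and then loses a proton to restore aromaticity. The closest known reaction type is the intramolecular Friedel–Crafts acylation of 3-aryloxypropanoic acids to chroman-4-ones. Ring B is closed as a six-membered ring by 6-exo attack of the arene on the acyl carbon C4, with the C4a–C8a bond of the arene inside the new ring. No new stereocentre is formed, and C2 should keep its S configuration because none of its bonds is broken. The step needs regioselectivity for C4a, which the substrate secures: of the two positions ortho to O1 one (C8) carries the methyl group, C4a is activated ortho/para by O1 and both hydroxyls, and the still more electron-rich carbon between the two hydroxyls (C6) cannot be reached by the three-atom tether. Room temperature and moderate dilution are chosen to hold back intermolecular acylation at C6 and acid-induced elimination of the phenol from C2.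

**Step 5**
Reactants: 6 (S)-5,7-dihydroxy-2,8-dimethylchroman-4-one; 7 prenyl bromide
Product: 8 (S)-5,7-dihydroxy-2,8-dimethyl-6-(3-methylbut-2-en-1-yl)chroman-4-one
Conditions: KOH (1.1 equiv), H2O, 0 °C
Reagents that add atoms: none
Why: Phenoxide C-alkylation (SN2 on prenyl bromide) at C6, the only unsubstituted ring carbon and the one flanked by both oxygens, is favoured over O-alkylation in the hydrogen-bonding aqueous medium and restores aromaticity by tautomerisation; one equivalent of base keeps C3 from being deprotonated, so C2 is not at risk.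

**Step 6**
Reactants: 8 (S)-5,7-dihydroxy-2,8-dimethyl-6-(3-methylbut-2-en-1-yl)chroman-4-one; 9 geranyl acetate
Product: 10 (2S,8R)-8-[(2E)-3,7-dimethylocta-2,6-dien-1-yl]-5-hydroxy-2,8-dimethyl-6-(3-methylbut-2-en-1-yl)-2,3-dihydro-4H-chromene-4,7(8H)-dione (target)
Conditions: Pd2(dba)3·CHCl3 (2.5 mol %), DACH-phenyl Trost ligand (7.5 mol %, enantiomer chosen for the 8R configuration), Cs2CO3 (1.0 equiv), THF, 0 °C to rt; dilute HCl work-up
Reagents that add atoms: none
Why: In this Tsuji–Trost allylic alkylation with dearomatisation, zerovalent palladium ionises geranyl acetate and the 7-phenoxide attacks the unsubstituted terminus of the π-geranyl complex of divalent palladium through C8 (methyl-bearing and less hindered than the prenyl-bearing C6, while O-allylation is reversible under the catalyst), giving the linear E-geranyl group, and the chiral pocket of the ligand selects the ring face so that C8 becomes R, the remote C2 centre exerting no useful bias.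

**Compound list**
1 | 2,4,6-trihydroxybenzaldehyde | O=Cc1c(O)cc(O)cc1O | starting material
2 | 2,4-bis(benzyloxy)-6-hydroxybenzaldehyde | O=Cc1c(O)cc(OCc2ccccc2)cc1OCc1ccccc1 | intermediate
3 | benzyl (R)-3-hydroxybutanoate | C[C@@H](O)CC(=O)OCc1ccccc1 | starting material
4 | benzyl (S)-3-[3,5-bis(benzyloxy)-2-formylphenoxy]butanoate | O=Cc1c(O[C@@H](C)CC(=O)OCc2ccccc2)cc(OCc2ccccc2)cc1OCc1ccccc1 | intermediate
5 | (S)-3-(3,5-dihydroxy-2-methylphenoxy)butanoic acid | Cc1c(O)cc(O)cc1O[C@@H](C)CC(=O)O | intermediate
6 | (S)-5,7-dihydroxy-2,8-dimethylchroman-4-one | Cc1c(O)cc(O)c2c1O[C@@H](C)CC2=O | intermediate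
7 | prenyl bromide (1-bromo-3-methylbut-2-ene) | CC(C)=CCBr | starting material
8 | (S)-5,7-dihydroxy-2,8-dimethyl-6-(3-methylbut-2-en-1-yl)chroman-4-one | Cc1c(O)c(CC=C(C)C)c(O)c2c1O[C@@H](C)CC2=O | intermediate
9 | geranyl acetate ((2E)-3,7-dimethylocta-2,6-dien-1-yl acetate) | CC(C)=CCC/C(C)=C/COC(C)=O | starting material
10 | (2S,8R)-8-[(2E)-3,7-dimethylocta-2,6-dien-1-yl]-5-hydroxy-2,8-dimethyl-6-(3-methylbut-2-en-1-yl)-2,3-dihydro-4H-chromene-4,7(8H)-dione | CC(C)=CCC/C(C)=C/C[C@@]1(C)C(=O)C(CC=C(C)C)=C(O)C2=C1O[C@@H](C)CC2=O | target

Total step count: 6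
Longest linear sequence: 6 steps (1 → 2 → 4 → 5 → 6 → 8 → 10)

**Steps most likely to fail**

Step 6. What may go wrong: attack of the π-geranyl complex at the prenyl-bearing C6 or at O7 instead of C8, and insufficient facial discrimination at C8 (the C8 epimers are diastereomers and should be separable, but material would be lost). The fallback replaces reliance on sterics by a blocking group; it sets out from compound 6 and comes back to the route at compound 10. Bromination of 6 with NBS (MeCN, 0 °C) at the only free ring carbon should give (S)-6-bromo-5,7-dihydroxy-2,8-dimethylchroman-4-one F1. The same palladium-catalysed geranylation with 9 then finds C8 as the only carbon that can be quaternised productively, because the bromine-bearing C6 is deactivated, and should give (2S,8R)-6-bromo-8-[(2E)-3,7-dimethylocta-2,6-dien-1-yl]-5-hydroxy-2,8-dimethyl-2,3-dihydro-4H-chromene-4,7(8H)-dione F2. Zn dust in AcOH at rt removes the bromine of the 2-bromo-1,3-dicarbonyl unit to give (2S,8R)-8-[(2E)-3,7-dimethylocta-2,6-dien-1-yl]-5-hydroxy-2,8-dimethyl-2,3-dihydro-4H-chromene-4,7(8H)-dione F3. C-Prenylation of this cyclic 1,3-dicarbonyl at C6 with prenyl bromide 7 (KOH, H2O, 0 °C) then gives 10.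

Step 4. What may go wrong: partial loss of the C2 configuration through acid-induced elimination of the phenol and re-addition by way of a crotonyl species, and intermolecular acylation at the carbon between the two free hydroxyls. The fallback cyclises a protected acid chloride at low temperature; it sets out from compound 4 and comes back to the route at compound 6. Ionic hydrogenation of the formyl group of 4 (Et3SiH, TFA, CH2Cl2, 0 °C) should give benzyl (S)-3-[3,5-bis(benzyloxy)-2-methylphenoxy]butanoate F4. Saponification (LiOH, THF/H2O, 0 °C) gives (S)-3-[3,5-bis(benzyloxy)-2-methylphenoxy]butanoic acid F5. Conversion to the acid chloride ((COCl)2, catalytic DMF, CH2Cl2) and ring closure with SnCl4 at −78 °C, again at the only open ortho position of O1, gives (S)-5,7-bis(benzyloxy)-2,8-dimethylchroman-4-one F6. Hydrogenolysis (H2, 10% Pd/C, EtOAc) then gives 6.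

Step 5. What may go wrong: O-alkylation at O7 and dearomatising prenylation at the methyl-bearing C8 in competition with attack at C6, and base-induced opening of ring B. The fallback delivers the prenyl group by a sigmatropic shift from O7; it sets out from compound 6 and comes back to the route at compound 8. Alkylation of the unchelated 7-hydroxyl with 3-chloro-3-methylbut-1-yne (K2CO3, KI, catalytic CuI, acetone, reflux) should give (S)-5-hydroxy-2,8-dimethyl-7-[(2-methylbut-3-yn-2-yl)oxy]chroman-4-one F7. Semihydrogenation (H2, Pd/CaCO3 poisoned with Pb(OAc)2, quinoline, EtOAc) gives (S)-5-hydroxy-2,8-dimethyl-7-[(2-methylbut-3-en-2-yl)oxy]chroman-4-one F8. Aromatic Claisen rearrangement (N,N-diethylaniline, 130 °C) moves the allyl unit with inversion of its ends to C6, the only ortho carbon of O7 that can rearomatise, and gives 8.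

**Further compounds**
F1 | step 6 | (S)-6-bromo-5,7-dihydroxy-2,8-dimethylchroman-4-one | Cc1c(O)c(Br)c(O)c2c1O[C@@H](C)CC2=O
F2 | step 6 | (2S,8R)-6-bromo-8-[(2E)-3,7-dimethylocta-2,6-dien-1-yl]-5-hydroxy-2,8-dimethyl-2,3-dihydro-4H-chromene-4,7(8H)-dione | CC(C)=CCC/C(C)=C/C[C@@]1(C)C(=O)C(Br)=C(O)C2=C1O[C@@H](C)CC2=O
F3 | step 6 | (2S,8R)-8-[(2E)-3,7-dimethylocta-2,6-dien-1-yl]-5-hydroxy-2,8-dimethyl-2,3-dihydro-4H-chromene-4,7(8H)-dione | CC(C)=CCC/C(C)=C/C[C@@]1(C)C(=O)C=C(O)C2=C1O[C@@H](C)CC2=O
F4 | step 4 | benzyl (S)-3-[3,5-bis(benzyloxy)-2-methylphenoxy]butanoate | Cc1c(O[C@@H](C)CC(=O)OCc2ccccc2)cc(OCc2ccccc2)cc1OCc1ccccc1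
F5 | step 4 | (S)-3-[3,5-bis(benzyloxy)-2-methylphenoxy]butanoic acid | Cc1c(O[C@@H](C)CC(=O)O)cc(OCc2ccccc2)cc1OCc1ccccc1
F6 | step 4 | (S)-5,7-bis(benzyloxy)-2,8-dimethylchroman-4-one | Cc1c(OCc2ccccc2)cc(OCc2ccccc2)c2c1O[C@@H](C)CC2=O
F7 | step 5 | (S)-5-hydroxy-2,8-dimethyl-7-[(2-methylbut-3-yn-2-yl)oxy]chroman-4-one | Cc1c(OC(C)(C)C#C)cc(O)c2c1O[C@@H](C)CC2=O
F8 | step 5 | (S)-5-hydroxy-2,8-dimethyl-7-[(2-methylbut-3-en-2-yl)oxy]chroman-4-one | Cc1c(OC(C)(C)C=C)cc(O)c2c1O[C@@H](C)CC2=O
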